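**Retrosynthetic overview**
1. Target 20 ⇐ (Z)-β-iodo-α-methylacrylate 19 (iodide exchanged for MeS last) ⇐ bis-allylic C–H oxidation of the skipped diene 18 ⇐ ester of bicyclic diol 12 with acid 17.
2. 12 ⇐ acyclic dienyne 11: rings A and B close together in one rhodium-catalysed intramolecular diene–alkyne [4+2] (bonds C4a–C8a and C5–C6); the syn C1/C2 pair on the tether sets the quaternary C8a.
3. 11 ⇐ terminal epoxide 10 + propargyl Grignard; 10 ⇐ triol 8; the diene of 8 ⇐ one-flask methylalumination/Pd coupling of alkyne 4 with bromo alcohol 6.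
4. 4 ⇐ Sharpless epoxide 2 of (E)-crotyl alcohol 1, opened at C3 by an alkynylalane (sets the carbinol and methyl stereocentres).
5. Ring order: no ring exists before step 8; rings A and B form simultaneously; acid 17 comes from propargyl alcohol in two steps.

Assumption: the target is read as the (1R,2R,8aR) bicycle (naphthalene numbering, used throughout) carrying a (2Z)-2-methyl-3-(methylsulfanyl)prop-2-enoate.

**Step 1**
Reactants: 1 (E)-but-2-en-1-ol
Product: 2 [(2R,3R)-3-methyloxiran-2-yl]methanol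
Conditions: Ti(OiPr)4 (5 mol %), D-(−)-diisopropyl tartrate (6 mol %), t-BuOOH (2 equiv), 4 Å sieves, CH2Cl2, −20 °C
Reagents that add atoms: tert-butyl hydroperoxide, CC(C)(C)OO
Why: Sharpless asymmetric epoxidation: the titanium–D-tartrate complex binds the allylic alcohol and delivers the peroxide oxygen to a single alkene face, setting C2 and C3 as (2R,3R) (typically above 90% ee).

**Step 2**
Reactants: 2 [(2R,3R)-3-methyloxiran-2-yl]methanol
Product: 3 (2S,3R)-3-methyl-5-(trimethylsilyl)pent-4-yne-1,2-diol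
Conditions: Me3SiC≡CH (3 equiv), n-BuLi (3 equiv), toluene, −78 °C; Et2AlCl (3 equiv), 0 °C; then 2, 0 → 23 °C
Reagents that add atoms: ethynyltrimethylsilane, C#C[Si](C)(C)C
Why: Hydroxyl-directed epoxide opening by a diethylalkynylalane: the aluminium alkoxide of 2 hands the alkynyl group to C3 from the rear (SN2, inversion) while C2 keeps its oxygen, so the trans-epoxide becomes the syn hydroxyl/methyl pair that later sits on C2 and C1 of the bicycle.

**Step 3**
Reactants: 3 (2S,3R)-3-methyl-5-(trimethylsilyl)pent-4-yne-1,2-diol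
Product: 4 (2S,3R)-3-methylpent-4-yne-1,2-diol
Conditions: K2CO3 (0.2 equiv), MeOH, 23 °C
Reagents that add atoms: none
Why: Carbonate-catalysed methanolysis of the C(sp)–Si bond (protodesilylation) frees the terminal alkyne needed for carbometalation; no stereocentre is involved.

**Step 4**
Reactants: 5 3-methylbuta-1,2-diene
Product: 6 3-bromo-2-methylbut-3-en-2-ol
Conditions: NBS (1.05 equiv), acetone–H2O 4:1, 0 °C
Reagents that add atoms: N-bromosuccinimide, O=C1CCC(=O)N1Br; water, O
Why: Electrophilic bromohydroxylation of the allene: bromine adds to the central carbon and water to the tertiary terminus of the bromonium/allyl cation (Markovnikov), giving the 2-bromoallylic tertiary alcohol.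

**Step 5**
Reactants: 4 (2S,3R)-3-methylpent-4-yne-1,2-diol; 6 3-bromo-2-methylbut-3-en-2-ol
Product: 8 (2S,3R,4E)-3,4,7-trimethyl-6-methylideneoct-4-ene-1,2,7-triol, via alkenylalane 7 (not isolated)
Conditions: AlMe3 (5 equiv), Cp2ZrCl2 (0.3 equiv), CH2Cl2, 0 → 23 °C; then 6 (1.3 equiv), Pd(PPh3)4 (5 mol %), ZnCl2 (0.5 equiv), THF, 23 → 45 °C
Reagents that add atoms: trimethylaluminium, C[Al](C)C
Why: Negishi zirconium-catalysed methylalumination (syn addition, methyl to the internal carbon, hence the E trisubstituted alkene) followed in the same flask by palladium-catalysed alkenyl–alkenyl cross-coupling of the alkenylalane (Negishi coupling, retention at both sp2 carbons); the hydroxyls travel as aluminium alkoxides and the stereocentres are untouched.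

**Step 6**
Reactants: 8 (2S,3R,4E)-3,4,7-trimethyl-6-methylideneoct-4-ene-1,2,7-triol
Product: 10 (4E,6R)-2,5-dimethyl-3-methylidene-6-[(2S)-oxiran-2-yl]hept-4-en-2-ol, via primary tosylate 9 (not isolated)
Conditions: NaH (3.3 equiv), 1-(4-methylbenzenesulfonyl)imidazole (1.05 equiv), THF, 0 → 23 °C
Reagents that add atoms: none
Why: The least hindered primary alkoxide is sulfonylated selectively and the neighbouring secondary alkoxide displaces the tosylate (intramolecular Williamson etherification), so the C–O bond at the stereocentre is never broken and its configuration is retained.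

**Step 7**
Reactants: 10 (4E,6R)-2,5-dimethyl-3-methylidene-6-[(2S)-oxiran-2-yl]hept-4-en-2-ol
Product: 11 (4E,6R,7R)-2,5,6-trimethyl-3-methylideneundec-4-en-10-yne-2,7-diol
Conditions: HC≡CCH2Br (3.5 equiv), Mg (4 equiv), HgCl2 (1 mol %), Et2O, 0 °C; then 10, −78 → −10 °C
Reagents that add atoms: propargyl bromide (used as its Grignard reagent), C#CCBr
Why: Ring opening of the terminal epoxide at its CH2 carbon by allenylmagnesium bromide reacting through its γ-carbon (SE2′ propargylation) installs the but-3-ynyl chain; the carbinol and methyl stereocentres are untouched and the extra Grignard only deprotonates the tertiary hydroxyl.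

**Step 8**
Reactants: 11 (4E,6R,7R)-2,5,6-trimethyl-3-methylideneundec-4-en-10-yne-2,7-diol
Product: 12 (1R,2R,8aR)-7-(2-hydroxypropan-2-yl)-1,8a-dimethyl-1,2,3,4,6,8a-hexahydronaphthalen-2-ol
Conditions: [RhCl(C8H14)2]2 (2.5 mol %; C8H14 = cyclooctene), P[OCH(CF3)2]3 (10 mol %), THF, 50 °C, argon
Reagents that add atoms: none
Why: Rhodium-catalysed intramolecular diene–alkyne [4+2] cycloaddition (oxidative cyclisation of the alkyne with the proximal alkene, allylrhodium metallacycle, reductive elimination) makes the C4a–C8a and C5–C6 bonds and so closes rings A and B together; because the new cyclohexa-1,4-diene must stay nearly coplanar with C4a=C5 the angular methyl is forced axial on ring A, and only the (8aR) diastereomer lets the chair-like tether keep the C1 methyl and C2 hydroxyl both equatorial (the epimer would need both axial with a 1,3-diaxial methyl/oxygen clash), which sets the quaternary centre cis to the C1 methyl.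

**Step 9**
Reactants: 13 prop-2-yn-1-ol
Product: 15 (2Z)-3-iodo-2-methylprop-2-en-1-ol, via alkenylmagnesium chelate 14 (not isolated)
Conditions: MeMgBr (2.5 equiv), CuI (10 mol %), THF, −10 → 23 °C; then I2 (1.3 equiv), −10 °C
Reagents that add atoms: methylmagnesium bromide, C[Mg]Br; iodine, [I][I]
Why: Copper-catalysed, alkoxide-directed anti-carbomagnesiation of the propargylic alkoxide (Duboudin–Jousseaume reaction) puts methyl on C2 and magnesium on C3 in a five-membered chelate cis to the CH2O group, and iodinolysis of the C–Mg bond with retention gives the Z iodide.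

**Step 10**
Reactants: 15 (2Z)-3-iodo-2-methylprop-2-en-1-ol
Product: 17 (2Z)-3-iodo-2-methylprop-2-enoic acid, via aldehyde 16 (not isolated)
Conditions: TEMPO (20 mol %), PhI(OAc)2 (2.3 equiv), MeCN–H2O 1:1, 23 °C
Reagents that add atoms: water, O
Why: Oxoammonium-mediated (TEMPO/PhI(OAc)2) oxidation in aqueous acetonitrile takes the allylic alcohol through the aldehyde and its hydrate to the acid under near-neutral conditions that leave the Z iodoalkene intact.

**Step 11**
Reactants: 12 (1R,2R,8aR)-7-(2-hydroxypropan-2-yl)-1,8a-dimethyl-1,2,3,4,6,8a-hexahydronaphthalen-2-ol; 17 (2Z)-3-iodo-2-methylprop-2-enoic acid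
Product: 18 (1R,2R,8aR)-7-(2-hydroxypropan-2-yl)-1,8a-dimethyl-1,2,3,4,6,8a-hexahydronaphthalen-2-yl (2Z)-3-iodo-2-methylprop-2-enoate
Conditions: DCC (1.2 equiv), DMAP (10 mol %), CH2Cl2, −10 → 23 °C
Reagents that add atoms: none
Why: Steglich esterification acylates the equatorial secondary hydroxyl while the tertiary allylic hydroxyl does not react; the C2–O bond is not broken, so C2 stays R, and the iodoacrylate both masks the alcohol during the oxidation and carries the handle for sulfur.

**Step 12**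
Reactants: 18 (1R,2R,8aR)-7-(2-hydroxypropan-2-yl)-1,8a-dimethyl-1,2,3,4,6,8a-hexahydronaphthalen-2-yl (2Z)-3-iodo-2-methylprop-2-enoate
Product: 19 (1R,2R,8aR)-7-(2-hydroxypropan-2-yl)-1,8a-dimethyl-6-oxo-1,2,3,4,6,8a-hexahydronaphthalen-2-yl (2Z)-3-iodo-2-methylprop-2-enoate
Conditions: Rh2(C6H10NO)4 (dirhodium tetracaprolactamate, 1 mol %), t-BuOOH (5 equiv), K2CO3 (0.5 equiv), CH2Cl2, 23 °C
Reagents that add atoms: tert-butyl hydroperoxide, CC(C)(C)OO
Why: Bis-allylic C–H oxidation by the tert-butylperoxyl radical from the dirhodium caprolactamate/t-BuOOH system attacks the doubly allylic C6 methylene (weakest C–H), and because the quaternary C8a blocks aromatisation the mixed peroxide collapses to the cross-conjugated dienone; sulfur is not yet present and the vinyl iodide, ester and tertiary alcohol are inert.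

**Step 13**
Reactants: 19 (1R,2R,8aR)-7-(2-hydroxypropan-2-yl)-1,8a-dimethyl-6-oxo-1,2,3,4,6,8a-hexahydronaphthalen-2-yl (2Z)-3-iodo-2-methylprop-2-enoate
Product: 20 (1R,2R,8aR)-7-(2-hydroxypropan-2-yl)-1,8a-dimethyl-6-oxo-1,2,3,4,6,8a-hexahydronaphthalen-2-yl (2Z)-2-methyl-3-(methylsulfanyl)prop-2-enoate
Conditions: NaSMe (1.1 equiv), THF, −20 → 0 °C
Reagents that add atoms: sodium methanethiolate, [Na+].[S-]C
Why: Nucleophilic vinylic substitution by addition–elimination: thiolate adds to the β-carbon of the iodoacrylate and iodide leaves from the ester enolate faster than C–C rotation, so the Z geometry is retained, while addition to the dienone is reversible and both of its β-carbons are hindered.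

**Compound list**
1 | (E)-but-2-en-1-ol | C/C=C/CO | starting material
2 | [(2R,3R)-3-methyloxiran-2-yl]methanol | OC[C@H]1O[C@@H]1C | intermediate
3 | (2S,3R)-3-methyl-5-(trimethylsilyl)pent-4-yne-1,2-diol | O[C@H](CO)[C@H](C)C#C[Si](C)(C)C | intermediate
4 | (2S,3R)-3-methylpent-4-yne-1,2-diol | O[C@H](CO)[C@H](C)C#C | intermediate
5 | 3-methylbuta-1,2-diene | CC(C)=C=C | starting material
6 | 3-bromo-2-methylbut-3-en-2-ol | CC(C)(O)C(Br)=C | intermediate
7 | [(1E,3R,4S)-4,5-bis(dimethylalumanyloxy)-2,3-dimethylpent-1-en-1-yl]dimethylalumane | C[Al](C)OC[C@@H](O[Al](C)C)[C@H](C)/C(C)=C/[Al](C)C | intermediate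
8 | (2S,3R,4E)-3,4,7-trimethyl-6-methylideneoct-4-ene-1,2,7-triol | O[C@H](CO)[C@H](C)/C(C)=C/C(=C)C(C)(C)O | intermediate
9 | (2S,3R,4E)-2,7-dihydroxy-3,4,7-trimethyl-6-methylideneoct-4-en-1-yl 4-methylbenzenesulfonate | Cc1ccc(cc1)S(=O)(=O)OC[C@@H](O)[C@H](C)/C(C)=C/C(=C)C(C)(C)O | intermediate
10 | (4E,6R)-2,5-dimethyl-3-methylidene-6-[(2S)-oxiran-2-yl]hept-4-en-2-ol | C1O[C@H]1[C@H](C)/C(C)=C/C(=C)C(C)(C)O | intermediate
11 | (4E,6R,7R)-2,5,6-trimethyl-3-methylideneundec-4-en-10-yne-2,7-diol | C#CCC[C@@H](O)[C@H](C)/C(C)=C/C(=C)C(C)(C)O | intermediate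
12 | (1R,2R,8aR)-7-(2-hydroxypropan-2-yl)-1,8a-dimethyl-1,2,3,4,6,8a-hexahydronaphthalen-2-ol | O[C@@H]1CCC2=CCC(C(C)(C)O)=C[C@]2(C)[C@H]1C | intermediate
13 | prop-2-yn-1-ol | C#CCO | starting material
14 | (2Z)-3-(bromomagnesio)-2-methylprop-2-en-1-olate, bromomagnesium salt | Br[Mg]/C=C(/C)CO[Mg]Br | intermediate
15 | (2Z)-3-iodo-2-methylprop-2-en-1-ol | I/C=C(/C)CO | intermediate
16 | (2Z)-3-iodo-2-methylprop-2-enal | I/C=C(/C)C=O | intermediate
17 | (2Z)-3-iodo-2-methylprop-2-enoic acid | I/C=C(/C)C(=O)O | intermediate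
18 | (1R,2R,8aR)-7-(2-hydroxypropan-2-yl)-1,8a-dimethyl-1,2,3,4,6,8a-hexahydronaphthalen-2-yl (2Z)-3-iodo-2-methylprop-2-enoate | I/C=C(/C)C(=O)O[C@@H]1CCC2=CCC(C(C)(C)O)=C[C@]2(C)[C@H]1C | intermediate
19 | (1R,2R,8aR)-7-(2-hydroxypropan-2-yl)-1,8a-dimethyl-6-oxo-1,2,3,4,6,8a-hexahydronaphthalen-2-yl (2Z)-3-iodo-2-methylprop-2-enoate | I/C=C(/C)C(=O)O[C@@H]1CCC2=CC(=O)C(C(C)(C)O)=C[C@]2(C)[C@H]1C | intermediate
20 | (1R,2R,8aR)-7-(2-hydroxypropan-2-yl)-1,8a-dimethyl-6-oxo-1,2,3,4,6,8a-hexahydronaphthalen-2-yl (2Z)-2-methyl-3-(methylsulfanyl)prop-2-enoate | CS/C=C(/C)C(=O)O[C@@H]1CCC2=CC(=O)C(C(C)(C)O)=C[C@]2(C)[C@H]1C | target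

**Step count and risks**

Total step count: 13 (steps 4, 9 and 10 are side branches).
Longest linear sequence: 10 steps (steps 1, 2, 3, 5, 6, 7, 8, 11, 12, 13).

The three steps most likely to fail:

Step 8 (the double ring closure). The diene terminus that becomes C8a is trisubstituted and the alkyne is terminal, so oligomerisation, rhodium–vinylidene chemistry at the free 4-pentynol unit, or simple non-reaction are possible. Fallback: change the 2π partner and the metal. Setting out from 11, the alkyne is C-silylated (n-BuLi, 3.2 equiv, then benzyl(chloro)dimethylsilane, mild acidic work-up to clear O-silyl groups) to give (4E,6R,7R)-11-[benzyl(dimethyl)silyl]-2,5,6-trimethyl-3-methylideneundec-4-en-10-yne-2,7-diol F3. C-Silyl alkynes cannot form vinylidenes and are the best substrates for the zerovalent nickel version of this bicyclisation (Ni(C8H12)2, C8H12 = cycloocta-1,5-diene, with tris(2-biphenylyl) phosphite, THF), which gives (1R,2R,8aR)-5-[benzyl(dimethyl)silyl]-7-(2-hydroxypropan-2-yl)-1,8a-dimethyl-1,2,3,4,6,8a-hexahydronaphthalen-2-ol F4. Bu4NF in THF then removes the silyl group from C5 by protodesilylation and the route is rejoined at 12.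

Step 5 (one-flask methylalumination and cross-coupling on a free diol with a hindered 1,1-disubstituted bromide). Methyl transfer to 6 or a stalled coupling is possible. Fallback: split the operation and reverse the coupling polarity. Setting out from 4, the same alkenylalane 7 is quenched with iodine to give (2S,3R,4E)-5-iodo-3,4-dimethylpent-4-ene-1,2-diol F1. In parallel, 2-methylbut-3-yn-2-ol is hydrostannylated at the internal carbon (Bu3SnH, Mo(CO)3(CNtBu)3 catalyst) to 2-methyl-3-(tributylstannyl)but-3-en-2-ol F2. A copper-assisted Stille coupling of F1 with F2 (Pd(PPh3)4, CuI, CsF, DMF) comes back to the route at 8.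

Step 13 (thiolate on the iodoacrylate in the presence of the dienone). Conjugate addition to the dienone or loss of the Z geometry would spoil the last step. Fallback: bring sulfur in on the acid and the ester in last. Setting out from 12, the secondary hydroxyl is silylated (Et3SiCl, imidazole) to 2-[(7R,8R,8aR)-8,8a-dimethyl-7-(triethylsilyloxy)-3,5,6,7,8,8a-hexahydronaphthalen-2-yl]propan-2-ol F5. The same bis-allylic oxidation as in step 12 gives (4aR,5R,6R)-3-(2-hydroxypropan-2-yl)-4a,5-dimethyl-6-(triethylsilyloxy)-5,6,7,8-tetrahydronaphthalen-2(4aH)-one F6, and Bu4NF frees (4aR,5R,6R)-6-hydroxy-3-(2-hydroxypropan-2-yl)-4a,5-dimethyl-5,6,7,8-tetrahydronaphthalen-2(4aH)-one F7. Separately, acid 17 is treated with NaSMe (2.2 equiv, DMF) to give (2Z)-2-methyl-3-(methylsulfanyl)prop-2-enoic acid F8. Yamaguchi esterification of F7 with F8 (2,4,6-trichlorobenzoyl chloride, Et3N, DMAP) arrives at 20.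

**Further compounds**
F1 | step 5 | (2S,3R,4E)-5-iodo-3,4-dimethylpent-4-ene-1,2-diol | O[C@H](CO)[C@H](C)/C(C)=C/I
F2 | step 5 | 2-methyl-3-(tributylstannyl)but-3-en-2-ol | CCCC[Sn](CCCC)(CCCC)C(=C)C(C)(C)O
F3 | step 8 | (4E,6R,7R)-11-[benzyl(dimethyl)silyl]-2,5,6-trimethyl-3-methylideneundec-4-en-10-yne-2,7-diol | C[Si](C)(Cc1ccccc1)C#CCC[C@@H](O)[C@H](C)/C(C)=C/C(=C)C(C)(C)O
F4 | step 8 | (1R,2R,8aR)-5-[benzyl(dimethyl)silyl]-7-(2-hydroxypropan-2-yl)-1,8a-dimethyl-1,2,3,4,6,8a-hexahydronaphthalen-2-ol | O[C@@H]1CCC2=C([Si](C)(C)Cc3ccccc3)CC(C(C)(C)O)=C[C@]2(C)[C@H]1C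
F5 | step 13 | 2-[(7R,8R,8aR)-8,8a-dimethyl-7-(triethylsilyloxy)-3,5,6,7,8,8a-hexahydronaphthalen-2-yl]propan-2-ol | CC[Si](CC)(CC)O[C@@H]1CCC2=CCC(C(C)(C)O)=C[C@]2(C)[C@H]1C
F6 | step 13 | (4aR,5R,6R)-3-(2-hydroxypropan-2-yl)-4a,5-dimethyl-6-(triethylsilyloxy)-5,6,7,8-tetrahydronaphthalen-2(4aH)-one | CC[Si](CC)(CC)O[C@@H]1CCC2=CC(=O)C(C(C)(C)O)=C[C@]2(C)[C@H]1C
F7 | step 13 | (4aR,5R,6R)-6-hydroxy-3-(2-hydroxypropan-2-yl)-4a,5-dimethyl-5,6,7,8-tetrahydronaphthalen-2(4aH)-one | O[C@@H]1CCC2=CC(=O)C(C(C)(C)O)=C[C@]2(C)[C@H]1C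
F8 | step 13 | (2Z)-2-methyl-3-(methylsulfanyl)prop-2-enoic acid | CS/C=C(/C)C(=O)O
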